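## Structural features

The target is a 1H-indole: a benzene ring (ring A, C3a–C4–C5–C6–C7–C7a) fused through the C3a–C7a bond to a pyrrole ring (ring B, N1–C2–C3–C3a–C7a). It carries three bromine atoms, two on neighbouring carbons of ring B (C2 and C3) and one on ring A at C7, the carbon next to the ring fusion on the nitrogen side; N1 keeps its hydrogen and C4, C5 and C6 are unsubstituted. The molecule is flat and has no stereocentre, so the whole problem is regiochemistry among the six C–H bonds of the parent heterocycle (the seventh hydrogen sits on nitrogen). The fragile part is ring B: N–H 2-bromoindoles and 2,3-dibromoindoles are sensitive to acid, light and air (hydrolysis towards oxindoles, oligomerisation). The C2–Br bond should therefore be made late and under mild conditions, and the free N–H is best carried through without a protecting group that would need harsh removal. The real difficulty is that electrophilic bromination follows the enamine polarity of ring B: it goes to C3 first and then spreads over C2, C5 and C6, while C7 is hardly reached. The key step uses the fact that the two awkward carbons, C2 and C7, are the two carbons flanking N1–H: C2–H is the most reactive C–H bond of indole towards an iridium boryl catalyst, and the free N1–H can hold the same catalyst over C7–H. Boron placed on these two carbons is then exchanged for bromine, and C3 is left to ordinary electrophilic substitution.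

## Logic of the disconnections

The C3–Br bond of 7 is cut first. C3 is the position an electrophile seeks by itself in an indole whose C2 is occupied, so this is the one bromine that needs no help, and removing it leads to 6, which keeps only the two "unnatural" bromines. The forward step must deliver exactly one electrophilic bromine under cold, acid-free conditions, so that ring A stays untouched and the labile C2–Br bond of ring B is neither hydrolysed nor lost in oligomerisation.

Next, both remaining C–Br bonds of 6 (C2–Br and C7–Br) are cut and replaced by C–B bonds, which leads to 4. Ipso substitution of a boronate copies the position of boron onto bromine, so the regiochemical problem moves from halogenation, where it has no clean answer, to C–H borylation, where it has one. The gain is that no bromine has to be placed at C2 or C7 by electrophilic substitution. The forward step must exchange both boron groups; the one at C2 is a heteroaryl boronate prone to protonolysis, so 4 must be used at once and the half-exchanged 5 must go on to 6 in the same flask.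

Finally the C2–B and C7–B bonds of 4 are cut, which leads back to 1 and 2, both catalogue chemicals. Two of the six C–H bonds of 1 are functionalised in one operation, with no protecting or directing group added and no ring to build. The forward step needs a catalyst that takes C2–H first (giving 3) and is then led by the free N–H to C7–H and not to the sterically open C5–H and C6–H. It also needs N1 to remain N–H and the reaction to stop after two borylations.

## Other disconnections considered

Alternative 1: The cut is the C7–C7a bond, so that ring A is closed onto a preformed pyrrole and arrives as a saturated ring with a ketone at C7, 1,4,5,6-tetrahydro-7H-indol-7-one A1. In the forward key step 4-(1H-pyrrol-3-yl)butanoic acid A2 is activated as a mixed anhydride and acylates the neighbouring α-carbon of the pyrrole in an intramolecular Friedel–Crafts reaction that closes the six-membered ring.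
- In its favour: the closure is onto the most nucleophilic pyrrole position, the tether fixes the oxygen function at C7 beyond doubt, and no transition metal is needed.
- Against it here: C7 arrives as C=O in a non-aromatic ring. Ring A would have to be dehydrogenated to the phenol 1H-indol-7-ol A3, and the C–O bond turned into C–Br through a sulfonate and a metal-catalysed halide exchange, all on an electron-rich N–H heterocycle that would probably need protection. A2 is a β-substituted pyrrole that has to be made. Both ring-B bromines would still have to be put in electrophilically, C2 after C3, which is the less controlled way.
- Structure: it builds a carbocycle that the chosen plan obtains ready-made in 1.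
- Mechanism: the acylation is at least the equal of the double borylation in reliability, and it is the better of the two in that its C7 regiochemistry is enforced by connectivity and not by a catalyst–substrate contact; it also avoids a protolabile C2 boronate.
- Step economy: it would take roughly ten steps against three.

Alternative 2: The cuts are N1–C2 and C3–Br, so that ring B is closed last with both of its bromines and the product of the key step is 2,3,7-tribromo-1-(methylsulfonyl)indole A4. In the forward key step N-[2-bromo-6-(bromoethynyl)phenyl]methanesulfonamide A5 is treated with the bromine electrophile used in step 3; the bromoalkyne is activated as a bromonium species and the sulfonamide nitrogen attacks the bromine-bearing alkyne carbon in a 5-endo-dig closure.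
- In its favour: all three bromines are placed by construction (C7 from the aniline, C2 from the bromoalkyne, C3 from the electrophile), and A4 is an electron-poor, N-protected indole that should be far easier to handle than an N–H 2-bromoindole.
- Against it here: A5 needs about four steps (chemoselective Sonogashira coupling on an aniline that already carries the C7 bromine, desilylation, bromination of the terminal alkyne, N-sulfonylation). A bromoalkyne is a poorer partner for an electrophile than a plain alkyne, so simple dibromination of the triple bond could compete with attack by the weakly nucleophilic sulfonamide. The methanesulfonyl group would have to be removed from nitrogen with strong nucleophiles or reducing metals, conditions that endanger the C2–Br bond (activated towards addition–elimination by the N-sulfonyl group) and the aryl bromide.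
- Structure: it is the equal or the better of the chosen plan, since no regioisomer can arise and the intermediates are stabilised by the N-substituent.
- Mechanism: the key step forms a ring and a C–Br bond at once, but the last deprotection is a weakness that the chosen plan does not have, because nitrogen is never protected there.
- Step economy: about seven steps against three.

Alternative 3: The cuts are C3a–C7a and C4–C5, an intramolecular Diels–Alder reaction of a furan that builds ring A and a saturated ring B together and gives tert-butyl 7-bromoindoline-1-carboxylate A6. In the forward key step tert-butyl (3-bromofuran-2-yl)(but-3-en-1-yl)carbamate A7 is heated; the tethered alkene adds across C2 and C5 of the furan, the oxygen bridge opens with help from the nitrogen lone pair, and loss of water aromatises the new six-membered ring.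
- In its favour: the bromine is carried in on C3 of the furan and ends at C7 with certainty, the step is metal-free, and A6 is a robust carbamate.
- Against it here: A7 requires a 2-amidofuran (Curtius rearrangement of the corresponding furoic acid, then N-alkylation). The unactivated alkene demands high temperature, at which the tert-butyl carbamate and the aminofuran are at risk. The product is an indoline, so carbamate removal and dehydrogenation to 7-bromoindole A8 would follow, and then two electrophilic brominations; the C2 one would have to pass through a 3,3-dibromoindolenine and a 1,2-shift. A8 is also a simple bromoindole for which the construction of two rings is a high price.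
- Structure: it makes both rings, while the chosen plan buys them in 1.
- Mechanism: the pericyclic key step is the equal or the better of a directed C–H borylation in regiochemical certainty, but it leaves the C2 bromine to the weakest method, where the chosen plan uses an ipso substitution.
- Step economy: about eight steps against three.

Key step: step 1

Remark on the chemistry (assumption): in step 1 both boron atoms of 2 are taken to end in C–B bonds, because the HBpin released in the first turnover is itself a borylating agent; the equation is then 1 + 2 → 4 + H2.

Remark on the chemistry (assumption): in step 2 the heteroaryl C2–B bond is taken to react before the aryl C7–B bond, which defines 5; the opposite order would lead to the same 6.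

Step 1
Reactants: 1 indole (1H-indole); 2 bis(pinacolato)diboron
Product: 4 2,7-bis(4,4,5,5-tetramethyl-1,3,2-dioxaborolan-2-yl)-1H-indole, via 2-(pinacolboryl)indole 3 (not isolated)
Conditions: [Ir(OMe)(cod)]2 (1.5 mol %), dtbpy (3 mol %), B2pin2 (1.3 equiv), THF, 65 °C, N2; short silica plug
Reagents that add atoms: none
Why: Iridium-catalysed aromatic C–H borylation, a known reaction type that has been taken as far as 2,7-diborylation on N–H indoles. [Ir(OMe)(cod)]2, dtbpy and 2 form a 16-electron tris(boryl) complex of trivalent iridium, (dtbpy)Ir(Bpin)3, which cleaves an aryl C–H bond by oxidative addition (or a boryl-assisted σ-bond metathesis) to a pentavalent iridium aryl hydride; C–B reductive elimination releases the boronate, and 2 or the HBpin formed from it restores the tris(boryl) complex. The first bond to react is C2–H, the most acidic and accessible C–H next to the heteroatom, which gives 3. In 3 the free N1–H is expected to hold the catalyst near C7–H, most plausibly through a hydrogen bond from N–H to an oxygen of a boryl ligand (coordination of nitrogen to the metal is the other explanation), so that the second boron goes to C7 and not to the sterically freer C5 or C6. For this the nitrogen must stay N–H: an N-boryl group would act as a steric shield and would be expected to send boron to C3, so no amine base is added and the boron reagent is kept to a small excess. No ring is closed and no stereocentre is formed. The selectivity needed is two of six C–H bonds; the reaction should stop at 4 because each remaining C–H bond is flanked by a boryl group (C3, C6), crowded by the ring fusion and C3 (C4) or undirected (C5), and because little boron reagent is left. Compound 4 is used without storage, since its C2–B bond is prone to protonolysis.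

Step 2
Reactants: 4 2,7-bis(4,4,5,5-tetramethyl-1,3,2-dioxaborolan-2-yl)-1H-indole
Product: 6 2,7-dibromo-1H-indole, via 2-bromo-7-(pinacolboryl)indole 5 (not isolated)
Conditions: CuBr2 (6 equiv), MeOH/THF/H2O, 70 °C, dark; aq. NH4Cl/NaHCO3 work-up
Reagents that add atoms: CuBr2 (copper dibromide), [Cu+2].[Br-].[Br-]
Why: Copper-mediated bromodeboronation of aryl pinacol boronates, an ipso substitution: the aryl group passes from boron to divalent copper, a second CuBr2 oxidises the arylcopper to a trivalent arylcopper bromide, and C–Br reductive elimination leaves CuBr, so each C–B bond consumes two CuBr2 and bromine appears exactly where boron was. The N–H and the new C–Br bonds should survive, and any bromination of C3 by the excess of CuBr2 would only anticipate step 3.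

Step 3
Reactants: 6 2,7-dibromo-1H-indole
Product: 7 2,3,7-tribromo-1H-indole
Conditions: NBS (1.0 equiv), THF, −40 → 0 °C, dark; aq. Na2S2O3/NaHCO3 work-up
Reagents that add atoms: N-bromosuccinimide (NBS), O=C1CCC(=O)N1Br
Why: Electrophilic aromatic substitution of an indole at C3: NBS attacks the enamine-like β-carbon of ring B to give an N-stabilised 3H-indolium σ-complex that loses the C3 proton. With C2 occupied, ring A deactivated by its own bromine, one equivalent of reagent and low temperature, substitution at C5 or C6 should not compete, and the cold, neutral conditions spare the labile C2–Br bond; no stereocentre is involved.

## Compound list

1 | indole (1H-indole) | c1ccc2[nH]ccc2c1 | starting material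
2 | bis(pinacolato)diboron | CC1(C)OB(OC1(C)C)B1OC(C)(C)C(C)(C)O1 | starting material
3 | 2-(4,4,5,5-tetramethyl-1,3,2-dioxaborolan-2-yl)-1H-indole | CC1(C)OB(OC1(C)C)c1cc2ccccc2[nH]1 | intermediate
4 | 2,7-bis(4,4,5,5-tetramethyl-1,3,2-dioxaborolan-2-yl)-1H-indole | CC1(C)OB(OC1(C)C)c1cc2cccc(B3OC(C)(C)C(C)(C)O3)c2[nH]1 | intermediate
5 | 2-bromo-7-(4,4,5,5-tetramethyl-1,3,2-dioxaborolan-2-yl)-1H-indole | CC1(C)OB(OC1(C)C)c1cccc2cc(Br)[nH]c12 | intermediate
6 | 2,7-dibromo-1H-indole | Brc1cc2cccc(Br)c2[nH]1 | intermediate
7 | 2,3,7-tribromo-1H-indole | Brc1[nH]c2c(Br)cccc2c1Br | target

## Step count and least certain steps

Total step count: 3. Longest linear sequence: 3 steps (1 → 4 → 6 → 7).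

Step 1 (key step). The likely failures are:
- a second borylation that stalls at 3;
- loss of direction in the second borylation (attack at C5 or C6 if the N–H contact with the catalyst is disturbed, or at C3 if an N–B bond forms);
- a third borylation when too much boron reagent is present;
- protonolysis of the C2–B bond during purification.

Fallback: setting out from 1, the nitrogen would first be silylated with Et2SiH2 under a ruthenium catalyst such as [RuCl2(p-cymene)]2 (dehydrogenative N–Si coupling) to give 1-(diethylsilyl)-1H-indole F1. With [IrCl(cod)]2, dtbpy, 2 and a trace of HBpin in THF at 80 °C the Si–H group should bind iridium as a silyl ligand and deliver the metal to the neighbouring C7–H, giving 1-(diethylsilyl)-7-(4,4,5,5-tetramethyl-1,3,2-dioxaborolan-2-yl)-1H-indole F2. Aqueous NaOAc would then cleave the N–Si bond to 7-(4,4,5,5-tetramethyl-1,3,2-dioxaborolan-2-yl)-1H-indole F3. A separate, undirected borylation of F3 with 2 (0.6 equiv) and [Ir(OMe)(cod)]2/dtbpy at room temperature to 40 °C would place the second boron at C2, the intrinsically preferred site of an N–H indole, and rejoin the route at 4. This reverses the order of the two C–B bond formations and replaces the weak N–H contact by a covalently bound directing group.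

Step 2. The likely failures are:
- protonolysis of the C2–B bond in hot aqueous methanol before copper takes the heteroaryl group, which would leave C2 without bromine;
- oxidation or oxidative coupling of the electron-rich N–H indole by divalent copper;
- decomposition of the 2-bromoindole during a long work-up.

Fallback: setting out from 4, the order of the two halogenation modes would be reversed. NBS (1 equiv, THF, −40 °C) should brominate C3 first and give 3-bromo-2,7-bis(4,4,5,5-tetramethyl-1,3,2-dioxaborolan-2-yl)-1H-indole F4. Its ring B is less electron-rich, so the C2–B bond should be less open to protonolysis and the heterocycle less open to oxidation by copper. CuBr2 in aqueous methanol would then exchange both C–B bonds and lead directly to 7, so that 6 is never handled.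

Step 3. The likely failures are:
- over-bromination of ring A, or oxidation, where the reagent is locally in excess;
- acid-triggered hydrolysis or oligomerisation of the N–H 2-bromoindole by traces of HBr;
- loss of product on silica.

If step 2 has already brominated part of the material at C3, the amount of NBS has to be matched to the 6 actually present.

Fallback: setting out from 6, the nitrogen would be acylated (Boc2O, DMAP cat., MeCN) to tert-butyl 2,7-dibromo-1H-indole-1-carboxylate F5. As a carbamate it has lost the enamine character that drives oligomerisation, and it could be brominated at C3 with NBS in DMF at room temperature to 40 °C to give tert-butyl 2,3,7-tribromo-1H-indole-1-carboxylate F6, a compound that can be purified without haste. K2CO3 in MeOH at room temperature would then remove the crowded carbamate from the weakly basic indole nitrogen and rejoin the route at 7.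

## Further compounds

F1 | step 1 | 1-(diethylsilyl)-1H-indole | CC[SiH](CC)n1ccc2ccccc21
F2 | step 1 | 1-(diethylsilyl)-7-(4,4,5,5-tetramethyl-1,3,2-dioxaborolan-2-yl)-1H-indole | CC[SiH](CC)n1ccc2cccc(B3OC(C)(C)C(C)(C)O3)c21
F3 | step 1 | 7-(4,4,5,5-tetramethyl-1,3,2-dioxaborolan-2-yl)-1H-indole | CC1(C)OB(OC1(C)C)c1cccc2cc[nH]c12
F4 | step 2 | 3-bromo-2,7-bis(4,4,5,5-tetramethyl-1,3,2-dioxaborolan-2-yl)-1H-indole | CC1(C)OB(OC1(C)C)c1[nH]c2c(B3OC(C)(C)C(C)(C)O3)cccc2c1Br
F5 | step 3 | tert-butyl 2,7-dibromo-1H-indole-1-carboxylate | CC(C)(C)OC(=O)n1c(Br)cc2cccc(Br)c21
F6 | step 3 | tert-butyl 2,3,7-tribromo-1H-indole-1-carboxylate | CC(C)(C)OC(=O)n1c(Br)c(Br)c2cccc(Br)c21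
A1 | alternative 1 | 1,4,5,6-tetrahydro-7H-indol-7-one | O=C1CCCc2cc[nH]c21
A2 | alternative 1 | 4-(1H-pyrrol-3-yl)butanoic acid | OC(=O)CCCc1cc[nH]c1
A3 | alternative 1 | 1H-indol-7-ol | Oc1cccc2cc[nH]c12
A4 | alternative 2 | 2,3,7-tribromo-1-(methylsulfonyl)indole | CS(=O)(=O)n1c(Br)c(Br)c2cccc(Br)c12
A5 | alternative 2 | N-[2-bromo-6-(bromoethynyl)phenyl]methanesulfonamide | CS(=O)(=O)Nc1c(Br)cccc1C#CBr
A6 | alternative 3 | tert-butyl 7-bromoindoline-1-carboxylate | CC(C)(C)OC(=O)N1CCc2cccc(Br)c21
A7 | alternative 3 | tert-butyl (3-bromofuran-2-yl)(but-3-en-1-yl)carbamate | CC(C)(C)OC(=O)N(CCC=C)c1occc1Br
A8 | alternative 3 | 7-bromo-1H-indole | Brc1cccc2cc[nH]c12
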